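Compounds are numbered 1–18 as in the steps and the compound list; the target is 18.

## Analysis of the target

Compound 18 is a flavanone, (2S)-2-(3-hydroxy-4-methoxyphenyl)-5,7-dimethoxy-8-(3-methylbut-2-enyl)chroman-4-one: a benzopyranone (rings A and C) that carries ring B at C2. Ring A is pentasubstituted, with O1 on C8a, the prenyl group on C8, methoxy groups on C7 and C5 and the carbonyl carbon C4 on C4a, so that only C6 bears hydrogen. The single stereocentre is C2 (S); no other centre can relay its configuration, so a reagent or catalyst must set it. C2 is benzylic, bound to O1 and β to the C4 ketone: base opens ring C by a retro-oxa-Michael reaction to an achiral open-chain enone, and strong acid can ionize the C2–O1 bond, so the centre is fragile once the ketone exists. The prenyl alkene forbids hydrogenolysis and is at risk from strong acid (Markovnikov addition, cyclization onto a neighbouring free phenol) and from electrophilic oxidants, and the ring B hydroxyl must stay distinct from three methyl ethers. The difficulty is therefore to place four different substituents on ring A in the right order and to create C2 enantioselectively under conditions that do not racemize it. The plan rests on reading ring C as a four-atom unit O1–C8a–C4a–C4 that belongs to ring A, with C4 at the aldehyde oxidation level, plus a two-carbon unit C3–C2 that is the vinyl group of a ring B styrene; joining the two forms C3–C4 and O1–C2 in one operation.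

## Retrosynthetic reasoning

**18 from 17.** The last operation is release of the ring B hydroxyl from the silyl ether 17. A tert-butyldimethylsilyl ether is chosen over an acetal-type group for two reasons. An acetal-type group would itself be ionizable by the acid of the key step, and it would need acid for removal at the end. The silyl ether falls to buffered fluoride, which touches neither the prenyl alkene nor the C2–O1 bond.

**17 from 16 and 15.** No skeletal bond is cut here; only the oxidation level at C4 is adjusted. The ketone 17 is traced to the carbinol 16, and 16 to the 4-methoxy ether 15. The gain is that C2 is created and carried while C4 is still sp3, so the retro-oxa-Michael pathway does not exist until the penultimate step. The C4 configuration is irrelevant, because the centre becomes a carbonyl.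

**15 from 10 and 13, through 14.** The cut is made at C3–C4 and O1–C2, the two ring C bonds that do not involve an aromatic carbon.
- Cutting at O1–C8a or C4–C4a instead would demand aryl–oxygen or aryl–carbon bond formation on a crowded, very electron-rich ring.
- The chosen cut divides the molecule into two fragments of similar size, acetal 10 (all of ring A plus C4) and styrene 13 (ring B plus C2 and C3).
- Forward, 10 must lose one methoxy group to give the methoxy-substituted ortho-quinone methide 14, and 13 must add across its O=C8a–C4a=C4 unit with control of the face that becomes C2.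

**10 from 9 and 7.** The acetal 10 is the protected, ionizable form of aldehyde 9. The C4a–C4 bond of 9 is cut back to phenol 7, whose only free ortho position is the one required. A chelation-directed ortho-formylation therefore has no regiochemical choice to make.

**7 from 5, and 5 from 4 and 3 (3 from 1).** The C8–prenyl bond is traced to an aromatic Claisen rearrangement of the tertiary allyl ether 5. Direct C-prenylation of a phloroglucinol-type phenol would give O/C and ortho/para mixtures, whereas the sigmatropic shift delivers the chain to an ortho carbon only. Because 3,5-dimethoxyphenol 4 is symmetric, both ortho positions are the same. Ether 5 comes from 4 and the tertiary allylic carbonate 3, which is made from alcohol 1.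

**13 from 12 and 11.** The vinyl group is cut at its double bond back to aldehyde 12, the silyl ether of isovanillin 11. Compound 11 already holds the ring B oxygen pattern with the hydroxyl and the methoxy group differentiated.

## Alternatives that were turned down

**Alternative 1:** Ring A is folded up last instead of being bought.
- Disconnection: C5–C6. The product A1, (2S)-5,7-dihydroxy-2-[4-methoxy-3-(methoxymethoxy)phenyl]-8-(3-methylbut-2-enyl)chroman-4-one, is traced to the dihydropyranone A2, methyl (2S)-2-[4-methoxy-3-(methoxymethoxy)phenyl]-6-(6-methyl-2-oxohept-5-en-3-yl)-4-oxo-2,3-dihydropyran-5-carboxylate. Its ester carbon is the future C5 and its methyl ketone supplies C6 and C7.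
- Forward key step: two equivalents of LiN(SiMe3)2 would remove the doubly activated proton at the future C8 and then a methyl proton. The terminal enolate carbon adds to the ester in a Claisen-type condensation, methoxide leaves and enolization gives the aromatic dihydroxy ring.
- For it: the carbon chain fixes the places of the prenyl group and the ring A oxygens, so no aromatic regiochemistry arises. C2 could be set earlier by a well-established asymmetric hetero-Diels–Alder construction of the 2-aryl-dihydropyranone. On both points it is at least as secure as the chosen route.
- Against it: A2 has the C2–O1 bond β to a carbonyl and is treated with excess strong base, which invites E1cB ring opening and loss of the stereocentre. A2 needs a long linear build-up (pyranone, C-acylation, chain extension, prenylation). A1 must then be methylated twice under base, one hydroxyl being chelated to the ketone, which again threatens C2.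
- Comparison: the chosen route buys both methyl ethers with phenol 4, never exposes a finished flavanone to base, and reaches its two cycloaddition partners in five and two steps.

**Alternative 2:** Ring C is closed on an aryne.
- Disconnection: O1–C8a and C4–C4a. The product A3, (2S)-5,7-dimethoxy-2-[4-methoxy-3-(methoxymethoxy)phenyl]-8-(3-methylbut-2-enyl)chroman-4-one, is the methoxymethyl ether of 18. It would come from the silylaryl triflate A4, 3,5-dimethoxy-6-(3-methylbut-2-enyl)-2-(trimethylsilyl)phenyl trifluoromethanesulfonate, and the hydroxy ester A5, methyl (3S)-3-hydroxy-3-[4-methoxy-3-(methoxymethoxy)phenyl]propanoate.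
- Forward key step: CsF would convert A4 into the aryne A6, 1,2-didehydro-3,5-dimethoxy-6-(3-methylbut-2-enyl)benzene. The alkoxide of A5 adds at C8a, the carbon remote from the C5 methoxy group, and the aryl anion at C4a closes onto the ester.
- For it: the route is convergent and arrives directly at the ketone oxidation level. C2 is made beforehand by a reliable, known asymmetric reaction (for example hydrogenation of the β-keto ester), so its enantiocontrol is more certain than in the chosen key step. The methoxy group directs the aryne regiochemistry correctly.
- Against it: A4 needs adjacent silyl and triflate groups on a pentasubstituted ring next to a prenyl group, which costs several steps from phenol 7. The secondary benzylic alkoxide of A5 is a poor aryne partner and is prone to retro-aldol cleavage and β-elimination under basic fluoride. The aryne sits beside allylic C–H bonds of the prenyl group, which invites ene-type side reactions. A3 would form in a hot, basic fluoride medium in which ring C can open and re-close, eroding the stereocentre.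
- Comparison: the chosen route has the weaker guarantee on enantioselectivity. In return it forms C2 under acid at low temperature, with C4 still sp3, from fragments that need no aryne precursor.

**Alternative 3:** Ring C is closed by palladium-catalysed aryl ether formation.
- Disconnection: O1–C8a. The product A7, (2S,4R)-5,7-dimethoxy-2-[4-methoxy-3-(methoxymethoxy)phenyl]-8-(3-methylbut-2-enyl)chroman-4-ol, is traced to the diol triflate A8, 2-[(1R,3S)-1,3-dihydroxy-3-[4-methoxy-3-(methoxymethoxy)phenyl]propyl]-3,5-dimethoxy-6-(3-methylbut-2-enyl)phenyl trifluoromethanesulfonate.
- Forward key step: zerovalent palladium, formed from Pd(OAc)2 and a bulky di-tert-butylbiarylphosphine, would insert into the C8a–O triflate bond and couple it with the C2 hydroxyl. The C4 hydroxyl cannot compete because it would close a four-membered ring.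
- For it: the carbinol centre is set by known asymmetric aldol or reduction chemistry and is not touched by the coupling. The end game (oxidation, deprotection) is as short as in the chosen route. On certainty of configuration it is stronger.
- Against it: the triflate is flanked by two ortho substituents on a very electron-rich ring, the worst case for oxidative addition. The palladium alkoxide of a secondary benzylic alcohol can undergo β-hydride elimination to a ketone and a reduced arene. The free C4 carbinol is an ionizable trioxygenated benzylic alcohol. A8 requires a long linear sequence (acylation of 7, triflation, aldol with a ring B aldehyde, stereoselective reduction) that controls two centres, one of which is then destroyed.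
- Comparison: the chosen route forms two bonds and the stereocentre in one convergent step and is clearly shorter.

Key step: step 8

## Route

Remarks on the chemistry:
- The catalyst enantiomer that gives the (2S) adduct is the one used in step 8. The sense of induction cannot be derived with certainty for this new substrate class.
- The reactive form of quinone methide 14 is assumed to be the E isomer.
- Carbinol 16 is carried as a mixture of C4 epimers, and its SMILES leaves C4 open, because C4 becomes a carbonyl in the next step.

Step 1
Reactants: 1 2-methylbut-3-en-2-ol
Product: 3 methyl 2-methylbut-3-en-2-yl carbonate, via lithium alkoxide 2 (not isolated)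
Conditions: n-BuLi, THF, −78 °C; then ClCO2Me, −78 °C → rt
Reagents that add atoms: methyl chloroformate, COC(=O)Cl
Why: O-Acylation of a pre-formed lithium alkoxide is the standard way to make carbonates of hindered tertiary allylic alcohols, which react sluggishly with amine bases alone.

Step 2
Reactants: 3 methyl 2-methylbut-3-en-2-yl carbonate; 4 3,5-dimethoxyphenol
Product: 5 1,3-dimethoxy-5-(2-methylbut-3-en-2-yloxy)benzene
Conditions: Pd(PPh3)4 (2 mol %), THF, 0 °C → rt
Reagents that add atoms: none
Why: Tsuji–Trost O-allylation: zerovalent palladium ionizes the carbonate with loss of CO2, the methoxide released deprotonates the phenol, and the phenoxide attacks the more substituted terminus of the 1,1-dimethylallyl complex under kinetic control to give the tertiary ether.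

Step 3
Reactants: 5 1,3-dimethoxy-5-(2-methylbut-3-en-2-yloxy)benzene
Product: 7 3,5-dimethoxy-2-(3-methylbut-2-enyl)phenol, via cyclohexadienone 6 (not isolated)
Conditions: N,N-diethylaniline, 130 °C
Reagents that add atoms: none
Why: Aromatic Claisen rearrangement: the [3,3] shift moves the chain to an ortho carbon with allylic transposition, so the tertiary ether gives the linear prenyl group, and dienone 6 tautomerizes to the phenol. The two ortho positions of 5 are equivalent and the basic solvent suppresses acid-catalysed chroman formation.

Step 4
Reactants: 7 3,5-dimethoxy-2-(3-methylbut-2-enyl)phenol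
Product: 9 2-hydroxy-4,6-dimethoxy-3-(3-methylbut-2-enyl)benzaldehyde, via hydroxymethylphenol 8 (not isolated)
Conditions: MgCl2, Et3N, (CH2O)n, MeCN, reflux; then cold 1 M HCl
Reagents that add atoms: formaldehyde (used as paraformaldehyde), C=O
Why: Casnati–Skattebøl ortho-formylation: the magnesium phenoxide delivers formaldehyde through a chelate to the only free ortho carbon, and the benzylic alkoxide 8 is oxidized by a second formaldehyde in an Oppenauer-type hydride transfer. The para position between the two methoxy groups is not reached by this chelate-directed process.

Step 5
Reactants: 9 2-hydroxy-4,6-dimethoxy-3-(3-methylbut-2-enyl)benzaldehyde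
Product: 10 2-(dimethoxymethyl)-3,5-dimethoxy-6-(3-methylbut-2-enyl)phenol
Conditions: HC(OMe)3 (5 equiv), PPTS (5 mol %), CH2Cl2, rt; Et3N quench, evaporation, used crude
Reagents that add atoms: trimethyl orthoformate, COC(OC)OC
Why: Acid-catalysed acetalization driven by the orthoformate as dehydrating agent; the weak pyridinium acid is not strong enough to cyclize the phenol onto the prenyl group. The product is kept base-stabilized and taken on without chromatography because it ionizes easily.

Step 6
Reactants: 11 isovanillin (3-hydroxy-4-methoxybenzaldehyde)
Product: 12 3-(tert-butyldimethylsilyloxy)-4-methoxybenzaldehyde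
Conditions: TBSCl, imidazole, DMF, rt
Reagents that add atoms: tert-butyldimethylsilyl chloride, CC(C)(C)[Si](C)(C)Cl
Why: Standard imidazole-mediated silylation of a phenol; the aryl silyl ether withstands the ylide of step 7 and the catalytic acid of steps 8 and 9.

Step 7
Reactants: 12 3-(tert-butyldimethylsilyloxy)-4-methoxybenzaldehyde
Product: 13 tert-butyl(5-ethenyl-2-methoxyphenoxy)dimethylsilane
Conditions: Ph3PCH3Br (1.2 equiv), n-BuLi (1.1 equiv), THF, 0 °C; then 12, 0 °C → rt
Reagents that add atoms: methyltriphenylphosphonium bromide, C[P+](c1ccccc1)(c1ccccc1)c1ccccc1.[Br-]
Why: Wittig methylenation of an aromatic aldehyde; a slight deficit of base relative to the phosphonium salt leaves no free alkyllithium to attack the silyl ether.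

Step 8
Reactants: 10 2-(dimethoxymethyl)-3,5-dimethoxy-6-(3-methylbut-2-enyl)phenol; 13 tert-butyl(5-ethenyl-2-methoxyphenoxy)dimethylsilane
Product: 15 (2S,4S)-2-[3-(tert-butyldimethylsilyloxy)-4-methoxyphenyl]-4,5,7-trimethoxy-8-(3-methylbut-2-enyl)chroman, via ortho-quinone methide 14 (not isolated)
Conditions: 3,3'-bis(2,4,6-triisopropylphenyl)-1,1'-binaphthyl-2,2'-diyl N-triflylphosphoramide (10 mol %, of the enantiomeric series that gives the (2S) adduct), 13 (2 equiv), slow addition of 10, 5 Å MS, toluene, −40 °C; Et3N quench
Reagents that add atoms: none
Why: Proposed new method: the chiral acid protonates one acetal oxygen of 10, methanol leaves, and the trioxygenated benzylic oxocarbenium ion gives up its phenol proton to the phosphoramide anion to form the methoxy ortho-quinone methide 14, which stays hydrogen-bonded to the acid; the terminal carbon of styrene 13 then attacks C4 while the ring A oxygen bonds to the benzylic carbon in a concerted but asynchronous inverse-demand oxa-[4+2] transition state. The closest known reaction types are the racemic acid-mediated annulation of salicylaldehyde acetals with styrenes to 4-alkoxyflavans and the chiral N-triflylphosphoramide-catalysed [4+2] addition of aryl-substituted ortho-quinone methides to styrenes; the new element is the enantioselective use of an alkoxy-substituted quinone methide. Ring C is closed by intermolecular hetero-Diels–Alder cycloaddition that forms C3–C4 and O1–C2 together; should the process be stepwise, the second bond forms when the phenol oxygen captures the C2 benzylic cation in a six-membered closure. C2 is controlled by the chiral phosphoramide anion, whose 3,3'-aryl groups shield one face of the bound quinone methide and so decide which enantiotopic face of the styrene is presented. C4 is set relative to C2 by the endo approach of the aryl group to the E-configured quinone methide, which leads to the 2,4-cis adduct. Regioselectivity follows from polarity, since C4 is the electrophilic terminus and the para-methoxy group of 13 stabilizes positive charge on the carbon that becomes C2. The step needs enantiofacial selectivity at C2 only, because C4 is oxidized away later, and it needs the acid to ionize the acetal without touching the prenyl group, the silyl ether or the C2–O1 bond of 15; low temperature, a non-polar solvent and sieves that take up the methanol should secure this.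

Step 9
Reactants: 15 (2S,4S)-2-[3-(tert-butyldimethylsilyloxy)-4-methoxyphenyl]-4,5,7-trimethoxy-8-(3-methylbut-2-enyl)chroman
Product: 16 (2S)-2-[3-(tert-butyldimethylsilyloxy)-4-methoxyphenyl]-5,7-dimethoxy-8-(3-methylbut-2-enyl)chroman-4-ol (both C4 epimers)
Conditions: PPTS (10 mol %), THF/H2O 4:1, rt
Reagents that add atoms: water, O
Why: SN1 solvolysis of a benzylic ether: the C4 cation is stabilized by O1 and the C5 methoxy group (ortho) and the C7 methoxy group (para), so it forms under very mild acid and is captured by the large excess of water. The C2–O1 bond, which would give only a para-methoxybenzyl cation, ionizes far more slowly, so C2 is not touched.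

Step 10
Reactants: 16 (2S)-2-[3-(tert-butyldimethylsilyloxy)-4-methoxyphenyl]-5,7-dimethoxy-8-(3-methylbut-2-enyl)chroman-4-ol
Product: 17 (2S)-2-[3-(tert-butyldimethylsilyloxy)-4-methoxyphenyl]-5,7-dimethoxy-8-(3-methylbut-2-enyl)chroman-4-one
Conditions: Dess–Martin periodinane, pyridine, CH2Cl2, 0 °C → rt
Reagents that add atoms: none
Why: Dess–Martin oxidation of a secondary benzylic alcohol; both C4 epimers converge on one ketone. The pyridine buffer keeps the medium from ionizing C4 and is too weak a base to open ring C, and the alkene and silyl ether are inert to the periodinane.

Step 11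
Reactants: 17 (2S)-2-[3-(tert-butyldimethylsilyloxy)-4-methoxyphenyl]-5,7-dimethoxy-8-(3-methylbut-2-enyl)chroman-4-one
Product: 18 (2S)-2-(3-hydroxy-4-methoxyphenyl)-5,7-dimethoxy-8-(3-methylbut-2-enyl)chroman-4-one
Conditions: Bu4NF, AcOH (1:1), THF, 0 °C
Reagents that add atoms: none
Why: Fluoride cleavage of an aryl silyl ether; acetic acid protonates the phenoxide as it forms, so no base is present to open ring C by retro-oxa-Michael reaction. The freed hydroxyl is meta to C2 and cannot open the ring through a quinone methide, and the prenyl group and methyl ethers are inert.

## Compound list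

1 | 2-methylbut-3-en-2-ol | CC(C)(O)C=C | starting material
2 | lithium 2-methylbut-3-en-2-olate | [Li+].[O-]C(C)(C)C=C | intermediate (not isolated)
3 | methyl 2-methylbut-3-en-2-yl carbonate | COC(=O)OC(C)(C)C=C | intermediate
4 | 3,5-dimethoxyphenol | COc1cc(O)cc(OC)c1 | starting material
5 | 1,3-dimethoxy-5-(2-methylbut-3-en-2-yloxy)benzene | COc1cc(OC)cc(OC(C)(C)C=C)c1 | intermediate
6 | 3,5-dimethoxy-6-(3-methylbut-2-enyl)cyclohexa-2,4-dien-1-one (racemic) | O=C1C=C(OC)C=C(OC)C1CC=C(C)C | intermediate (not isolated)
7 | 3,5-dimethoxy-2-(3-methylbut-2-enyl)phenol | COc1cc(O)c(CC=C(C)C)c(OC)c1 | intermediate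
8 | 2-(hydroxymethyl)-3,5-dimethoxy-6-(3-methylbut-2-enyl)phenol (as its magnesium salt) | COc1cc(OC)c(CC=C(C)C)c(O)c1CO | intermediate (not isolated)
9 | 2-hydroxy-4,6-dimethoxy-3-(3-methylbut-2-enyl)benzaldehyde | COc1cc(OC)c(CC=C(C)C)c(O)c1C=O | intermediate
10 | 2-(dimethoxymethyl)-3,5-dimethoxy-6-(3-methylbut-2-enyl)phenol | COC(OC)c1c(OC)cc(OC)c(CC=C(C)C)c1O | intermediate
11 | isovanillin (3-hydroxy-4-methoxybenzaldehyde) | COc1ccc(C=O)cc1O | starting material
12 | 3-(tert-butyldimethylsilyloxy)-4-methoxybenzaldehyde | COc1ccc(C=O)cc1O[Si](C)(C)C(C)(C)C | intermediate
13 | tert-butyl(5-ethenyl-2-methoxyphenoxy)dimethylsilane | COc1ccc(C=C)cc1O[Si](C)(C)C(C)(C)C | intermediate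
14 | (6E)-3,5-dimethoxy-6-(methoxymethylidene)-2-(3-methylbut-2-enyl)cyclohexa-2,4-dien-1-one | CO/C=C1\C(OC)=CC(OC)=C(CC=C(C)C)C1=O | intermediate (not isolated)
15 | (2S,4S)-2-[3-(tert-butyldimethylsilyloxy)-4-methoxyphenyl]-4,5,7-trimethoxy-8-(3-methylbut-2-enyl)chroman | COc1ccc([C@@H]2C[C@H](OC)c3c(OC)cc(OC)c(CC=C(C)C)c3O2)cc1O[Si](C)(C)C(C)(C)C | intermediate
16 | (2S)-2-[3-(tert-butyldimethylsilyloxy)-4-methoxyphenyl]-5,7-dimethoxy-8-(3-methylbut-2-enyl)chroman-4-ol (both C4 epimers) | COc1ccc([C@@H]2CC(O)c3c(OC)cc(OC)c(CC=C(C)C)c3O2)cc1O[Si](C)(C)C(C)(C)C | intermediate
17 | (2S)-2-[3-(tert-butyldimethylsilyloxy)-4-methoxyphenyl]-5,7-dimethoxy-8-(3-methylbut-2-enyl)chroman-4-one | COc1ccc([C@@H]2CC(=O)c3c(OC)cc(OC)c(CC=C(C)C)c3O2)cc1O[Si](C)(C)C(C)(C)C | intermediate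
18 | (2S)-2-(3-hydroxy-4-methoxyphenyl)-5,7-dimethoxy-8-(3-methylbut-2-enyl)chroman-4-one | COc1ccc([C@@H]2CC(=O)c3c(OC)cc(OC)c(CC=C(C)C)c3O2)cc1O | target

## Step count and least certain steps

Total step count: 11. Longest linear sequence: 9 steps (steps 1–5, then 8–11); the ring B branch (steps 6 and 7) is 2 steps.

**Step 8 (key step).** Four processes threaten it.
- Poor facial selectivity: the substituent on C4 of the quinone methide is a small methoxy group, not the aryl group of the known cases, so the catalyst pocket has less to hold.
- Friedel–Crafts oligomerization: the free C6 position of ring A in 10 or 15 is a nucleophile of about the same strength as the styrene and can attack the cation.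
- Acid-induced oligomerization of the electron-rich styrene.
- Loss of enantiomeric purity by re-ionization of the C2–O1 bond of the product.

The fallback gives up catalyst control and resolves afterwards, using known chemistry only. It sets out from 10 and 13.
- An achiral acid (catalytic Tf2NH, CH2Cl2, −40 °C) should effect the known racemic annulation to racemic 2-[3-(tert-butyldimethylsilyloxy)-4-methoxyphenyl]-4,5,7-trimethoxy-8-(3-methylbut-2-enyl)chroman F1.
- Aqueous PPTS then gives racemic 2-[3-(tert-butyldimethylsilyloxy)-4-methoxyphenyl]-5,7-dimethoxy-8-(3-methylbut-2-enyl)chroman-4-ol F2.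
- Dess–Martin oxidation gives racemic 2-[3-(tert-butyldimethylsilyloxy)-4-methoxyphenyl]-5,7-dimethoxy-8-(3-methylbut-2-enyl)chroman-4-one F3.
- Kinetic resolution of F3 by asymmetric transfer hydrogenation with RuCl(p-cymene)[(R,R)-TsDPEN] and HCO2H/Et3N should reduce the (2R)-ketone to (2R,4R)-2-[3-(tert-butyldimethylsilyloxy)-4-methoxyphenyl]-5,7-dimethoxy-8-(3-methylbut-2-enyl)chroman-4-ol F4. The prediction is by analogy with the reduction of 4-chromanone; the catalyst antipode is taken if the preference is reversed.
- The (2S)-ketone is left behind and separated by chromatography, and the route is rejoined at 17, at the price of at most half the material.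

**Step 5.** The aldehyde of 9 is a deactivated, hydrogen-bonded vinylogous carbonate, so acetalization may stop short. The acetal 10 may also revert to 9 by hydrolysis during isolation, because its ionization is so easy. The fallback is not to isolate it. It sets out from 9: aldehyde 9, trimethyl orthoformate and styrene 13 are combined with the acid catalyst of step 8, so that 10 forms and is consumed in one flask (the three-component form of the annulation). The route is rejoined at 15.

**Step 9.** The C4 cation may lose a C3 proton to give the C3=C4 alkene, or be captured by ring A of a second molecule; such cations are the electrophiles of flavan oligomer chemistry. Either process would compete with capture by water. The fallback avoids the free cation and the carbinol altogether. It sets out from 15: DDQ in CH2Cl2/pH 7 buffer at 0 °C should abstract hydride from C4–H, by far the most hydridic position (α to the methoxy group and benzylic to the trioxygenated ring). The resulting oxocarbenium ion adds water and collapses to the ketone, so the route is rejoined at 17 with step 10 omitted.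

**Step 2.** The tertiary ether is the kinetic product. Prolonged contact with the palladium catalyst may equilibrate it to the linear prenyl ether or lead to C-allylation of the electron-rich ring, and either outcome would misdirect the Claisen step. The fallback sets out from 4. Etherification with 3-chloro-3-methylbut-1-yne (DBU, catalytic CuCl2, MeCN, 0 °C) should give 1,3-dimethoxy-5-(2-methylbut-3-yn-2-yloxy)benzene F5. Semi-hydrogenation of F5 (H2, Pd on CaCO3 poisoned with Pb(OAc)2, quinoline, EtOAc) rejoins the route at 5.

## Further compounds

F1 | step 8 | racemic 2-[3-(tert-butyldimethylsilyloxy)-4-methoxyphenyl]-4,5,7-trimethoxy-8-(3-methylbut-2-enyl)chroman | COc1ccc(C2CC(OC)c3c(OC)cc(OC)c(CC=C(C)C)c3O2)cc1O[Si](C)(C)C(C)(C)C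
F2 | step 8 | racemic 2-[3-(tert-butyldimethylsilyloxy)-4-methoxyphenyl]-5,7-dimethoxy-8-(3-methylbut-2-enyl)chroman-4-ol | COc1ccc(C2CC(O)c3c(OC)cc(OC)c(CC=C(C)C)c3O2)cc1O[Si](C)(C)C(C)(C)C
F3 | step 8 | racemic 2-[3-(tert-butyldimethylsilyloxy)-4-methoxyphenyl]-5,7-dimethoxy-8-(3-methylbut-2-enyl)chroman-4-one | COc1ccc(C2CC(=O)c3c(OC)cc(OC)c(CC=C(C)C)c3O2)cc1O[Si](C)(C)C(C)(C)C
F4 | step 8 | (2R,4R)-2-[3-(tert-butyldimethylsilyloxy)-4-methoxyphenyl]-5,7-dimethoxy-8-(3-methylbut-2-enyl)chroman-4-ol | COc1ccc([C@H]2C[C@@H](O)c3c(OC)cc(OC)c(CC=C(C)C)c3O2)cc1O[Si](C)(C)C(C)(C)C
F0 | step 5 | none | none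
F0 | step 9 | none | none
F5 | step 2 | 1,3-dimethoxy-5-(2-methylbut-3-yn-2-yloxy)benzene | COc1cc(OC)cc(OC(C)(C)C#C)c1
A1 | alternative 1 | (2S)-5,7-dihydroxy-2-[4-methoxy-3-(methoxymethoxy)phenyl]-8-(3-methylbut-2-enyl)chroman-4-one | COc1ccc([C@@H]2CC(=O)c3c(O)cc(O)c(CC=C(C)C)c3O2)cc1OCOC
A2 | alternative 1 | methyl (2S)-2-[4-methoxy-3-(methoxymethoxy)phenyl]-6-(6-methyl-2-oxohept-5-en-3-yl)-4-oxo-2,3-dihydropyran-5-carboxylate | COC(=O)C1=C(C(CC=C(C)C)C(C)=O)O[C@H](c2ccc(OC)c(OCOC)c2)CC1=O
A3 | alternative 2 | (2S)-5,7-dimethoxy-2-[4-methoxy-3-(methoxymethoxy)phenyl]-8-(3-methylbut-2-enyl)chroman-4-one | COc1ccc([C@@H]2CC(=O)c3c(OC)cc(OC)c(CC=C(C)C)c3O2)cc1OCOC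
A4 | alternative 2 | 3,5-dimethoxy-6-(3-methylbut-2-enyl)-2-(trimethylsilyl)phenyl trifluoromethanesulfonate | COc1cc(OC)c([Si](C)(C)C)c(OS(=O)(=O)C(F)(F)F)c1CC=C(C)C
A5 | alternative 2 | methyl (3S)-3-hydroxy-3-[4-methoxy-3-(methoxymethoxy)phenyl]propanoate | COC(=O)C[C@H](O)c1ccc(OC)c(OCOC)c1
A6 | alternative 2 | 1,2-didehydro-3,5-dimethoxy-6-(3-methylbut-2-enyl)benzene | COC1=CC(OC)=C(CC=C(C)C)C#C1
A7 | alternative 3 | (2S,4R)-5,7-dimethoxy-2-[4-methoxy-3-(methoxymethoxy)phenyl]-8-(3-methylbut-2-enyl)chroman-4-ol | COc1ccc([C@@H]2C[C@@H](O)c3c(OC)cc(OC)c(CC=C(C)C)c3O2)cc1OCOC
A8 | alternative 3 | 2-[(1R,3S)-1,3-dihydroxy-3-[4-methoxy-3-(methoxymethoxy)phenyl]propyl]-3,5-dimethoxy-6-(3-methylbut-2-enyl)phenyl trifluoromethanesulfonate | COc1ccc([C@@H](O)C[C@@H](O)c2c(OC)cc(OC)c(CC=C(C)C)c2OS(=O)(=O)C(F)(F)F)cc1OCOC
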